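## Structural features

The target (19) is an achiral para-depside, C30H38O9: a 2-hydroxy-4-methoxy-6-(2-oxoheptyl)benzoyl unit (ring A, C1–C6, carbonyl carbon on C1) esterifies O4′ of 2-methoxy-6-(2-oxoheptyl)benzoic acid (ring B, C1′–C6′). There are no stereocentres, so the problem is one of regiochemistry and functional-group compatibility. Both rings are β-resorcylates with the same carbon pattern (carboxyl on C1, oxygens on C2 and C4, a CH2–CO–C5H11 chain on C6) and differ only in their oxygens: ring A has O2–H free and O4 methylated, ring B has O2′ methylated and O4′ acylated. The fragile points are the aryl ester between the rings, the free salicylic-type acid of ring B, and above all the two 2-oxoalkyl chains ortho to a carboxyl carbon, whose enols can close onto that carbon to give 3-pentylisocoumarins when the carboxyl is activated or strong acid is present. The real difficulty is threefold: telling O2 from O4 in opposite senses on two nearly identical rings, acylating a phenol with a 2,6-disubstituted benzoic acid without isocoumarin closure, and unmasking ketones and acid at the end without touching the depside ester. The key step exploits the 1,3-relationship of O2 and O4 to the C1 carboxyl and the C6 side chain in ring A (identically in ring B): C1, its carboxyl and C2 come from a malonate and C3–C6 with the side chain from an enone, so both oxygens arrive as the carbonyls of a 1,3-dione, the carboxyl arrives as a benzyl ester, and one annulation product serves both rings. After aromatization O2–H is chelated to the ester carbonyl and O4–H is not, which is the handle used to treat the two oxygens differently.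

## Logic of the disconnections

19 to 18: the benzyl–oxygen bond on the ring B carboxyl is restored. The acid is then revealed last by neutral hydrogenolysis, so no acid, base or activating agent meets an oxoalkyl-substituted benzoic acid. The forward step must spare two aliphatic ketones and the aryl ester.

18 to 17: both side-chain C=O groups go back to dioxolanes (four C–O bonds). In 17 no ketone enol exists that could lactonize onto either carboxyl carbon. The forward hydrolysis must be mild enough to spare the aryl ester, and it is run while the ring B carboxyl is still an ester.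

17 to 13 + 16: the C(=O)–O4′ bond between the rings is cut. This is the only convergent cut and gives two pieces of nearly equal size. It demands that 16 has a single free phenol and that O2–H of 13 is a poor nucleophile, which its hydrogen bond to the carboxyl should secure.

13 to 12 to 11: the benzyl ester is restored (13 to 12) and the O4–CH3 bond is cut (12 to 11). This leads to a compound with two hydroxyls of different reactivity. The forward methylation must stop after one methyl group, which chelation of O2–H allows under mild conditions.

16 to 15 to 14 to 11: O4′–H is capped with allyl (16 to 15), the O2′–CH3 bond is cut (15 to 14), and the O4′–allyl bond is cut (14 to 11). Both halves thus converge on 11. The forward steps need allylation on O4′ only, forced methylation of the chelated O2′–H, and an allyl removal that spares benzyl ester and dioxolane.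

11 to 8: two hydrogens are added back to the ring (on C6 and C5, with C1 becoming sp3), tracing the arene to a 1,3-dione. This opens the way to annulation chemistry. The forward dehydrogenation must generate no strong acid (dioxolane) and use no hydrogen-transfer metal surface (benzyl ester).

8 to 5 + 6 (through 7): bonds C1–C6 and C2–C3 are cut. The ring falls into a malonate and an enone, both simple and achiral. The forward step needs 1,4-addition and then closure from the methyl carbon only.

5 to 3 + 4: the C3=C4 double bond of the enone is cut. This gives an aldehyde and a stabilized ylide; the forward olefination must run without base strong enough to open the β-ketal.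

3 to 2 to 1: the aldehyde is traced to the ester and the dioxolane to the ketone. 1 is a commercial β-keto ester that already holds the whole side chain. The forward reduction must stop at the aldehyde.

## Other disconnections considered

Alternative 1: The cut removes C2–C5 of ring A as a four-carbon diene and leaves C1 and C6 as an alkyne already esterified to ring B. Bonds C1–C2 and C5–C6 are broken, giving the aryl ynoate A2 and the oxygenated diene A3. Forward, the CH2 terminus of A3 should bond to the ynoate β-carbon (C6) and its ketene-acetal carbon to the α-carbon (C1); loss of methanol and of the silyl group would give the bis-ketal depside A1, which is the same compound as 17.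
- In favour: the inter-ring ester is made from an unhindered alkynoic acid, not from a 2,6-disubstituted salicylic acid, so step 11 of the chosen plan has no counterpart; here the alternative is the better. Ring A arrives with O4 methylated, O2 free and at the arene oxidation level, so neither an oxidant nor a phenol differentiation is needed for ring A; here it is equal or better.
- Against: 16 must still be made, and it has the same carbon pattern as ring A, so steps 1–5 and 8–10 would be needed anyway. The CH2 of A2 lies between an alkyne and a ketal and should isomerize easily to an allenoate under base. A2 is an activated aryl ester open to attack by A3 at the carbonyl carbon. A3 is moisture-sensitive.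
- Comparison: on structure both plans meet at the same protected depside. On mechanism a polarized cycloaddition with elimination replaces conjugate addition, Claisen closure and a separate dehydrogenation. On step economy the saved oxidation and methylation are offset by the separate alkynoic acid portion and by 16, so the count should be level or somewhat longer.

Alternative 2: The cut is on ring B, at the bonds from C1′ to the carboxyl carbon and from C6′ to the side-chain CH2. Both carbons are traced to 6, inserted into the C1′–C6′ aryne generated from the silyl triflate A5. Forward, CsF releases the aryne; the malonate carbon adds to C6′ (remote from the methoxy group, so the aryl anion develops at C1′ next to that oxygen); the anion attacks one ester carbonyl and fragmentation moves that carboxyl to C1′, giving the homophthalate A4.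
- In favour: O2′ and O4′ differ from the outset (methyl against methoxymethyl) on a ring that is never a dione, so no aromatization and no phenol differentiation are needed for ring B; on this point the alternative is better. The methoxy group dictates the regiochemistry, and two C–C bonds form in one mild step, which equals the annulation.
- Against: A4 carries an acetic ester where the target needs a 2-oxoheptyl chain. The two benzyl esters would have to be told apart and the aliphatic one turned into a pentyl ketone on a homophthalate, which has an acidic benzylic CH2 and tends to close to isocoumarins. The ketone would then need acid ketalization, and the methoxymethyl ether would have to come off under acid in the presence of the dioxolane, which is not orthogonal. A5 needs several steps of its own, plain α-arylation without insertion competes, and only ring B is addressed.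
- Comparison: on structure it reaches a ring B precursor still lacking the side chain, whereas the chosen plan reaches 16 with the chain in place. On mechanism the two are equal in bonds formed. On step economy it should be clearly longer, since ring A still needs steps 1–7.

Alternative 3: The cut is the C1′–C6′ bond of ring B (equally C1–C6 of ring A), which unravels the resorcylate into the open-chain trioxo ester A8 and, further back, the diketo-dioxinone A7. Forward, heating A7 with benzyl alcohol should expel acetone and trap the resulting ketene as A8, whose C2 carbon adds to the C7 ketone and dehydrates to the resorcylate A6, identical with 11.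
- In favour: the ring forms directly at the arene oxidation level, so the dehydrogenation of step 5 disappears; here the alternative is better. The ester group is chosen by the trapping alcohol, and since A6 is 11, steps 6–13 follow unchanged, so the plans are equal from there on.
- Against: A7 must be built by successive C-acylations of dioxinone enolates with an activated derivative of the acid corresponding to 2. That is about as many steps as the way to 8, with strong bases on polycarbonyl compounds that are tautomeric mixtures and hard to purify. In A8 the C7 ketone has on its far side a CH2 attached to the ketal carbon, so enolization that way can open the dioxolane by β-elimination. Pyrone formation by O-cyclization competes with the aldol closure.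
- Comparison: on structure both give the same resorcylate. On mechanism an aldol condensation driven by aromatization replaces conjugate addition, Claisen closure and oxidation. On step economy the counts should be about equal, and the choice rests on the cheap, stable reagents of the malonate–enone chemistry.

Key step: step 4

Remarks on the chemistry:
- Ring atoms are numbered C1–C6 (ring A) and C1′–C6′ (ring B) from the carbon bearing the carboxyl carbon. Compounds 7, 8 and 9 are racemic (one enantiomer drawn); their stereocentres vanish in step 5.
- The Claisen closure of step 4 is classed as 6-(enolendo)-exo-trig, because both enolate carbons C3 and C4 become ring atoms; it is not an enolexo closure.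
- Iodine in methanol is not used for the aromatization: the hydrogen iodide it generates in methanol would exchange or hydrolyse the dioxolane and endanger the benzyl ester. In the dihydro ring O2 and O4 are the two ends of one vinylogous acid, so a kinetic O-alkylation cannot be relied on to choose between them. The ring is therefore dehydrogenated as its bis-silyl dienol ether, and O2 and O4 are told apart on the arene by chelation.
- Ring B is not built from an orsellinate: the material from step 5 is divided between the ring A branch (steps 6–7) and the ring B branch (steps 8–10), which is shorter.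

## Steps

Step 1
Reactants: 1 methyl 3-oxooctanoate
Product: 2 methyl 2-(2-pentyl-1,3-dioxolan-2-yl)acetate
Conditions: HOCH2CH2OH (3 equiv), p-TsOH·H2O (cat.), PhMe, reflux, azeotropic removal of water
Reagents that add atoms: ethylene glycol, OCCO
Why: Acid-catalysed ketalization; the ketone is far more electrophilic than the ester and removal of water drives the equilibrium to the dioxolane.

Step 2
Reactants: 2 methyl 2-(2-pentyl-1,3-dioxolan-2-yl)acetate
Product: 3 2-(2-pentyl-1,3-dioxolan-2-yl)acetaldehyde
Conditions: (i-Bu)2AlH (1.05 equiv), CH2Cl2, −78 °C; MeOH, then aq. potassium sodium tartrate; crude product used at once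
Reagents that add atoms: none
Why: Partial reduction of an ester; the tetrahedral aluminium hemiacetal, chelated by a dioxolane oxygen, should persist at −78 °C and release the aldehyde only on work-up. The β,β-dialkoxy aldehyde is not chromatographed, to avoid β-elimination.

Step 3
Reactants: 3 2-(2-pentyl-1,3-dioxolan-2-yl)acetaldehyde; 4 1-(triphenylphosphoranylidene)propan-2-one
Product: 5 (E)-5-(2-pentyl-1,3-dioxolan-2-yl)pent-3-en-2-one
Conditions: CH2Cl2, rt → 40 °C
Reagents that add atoms: none
Why: Wittig olefination with a stabilized ylide, which is nearly neutral (no opening of the β-ketal) and should give the E-enone under thermodynamic control of the oxaphosphetane pathway.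

Step 4
Reactants: 5 (E)-5-(2-pentyl-1,3-dioxolan-2-yl)pent-3-en-2-one; 6 dibenzyl malonate
Product: 8 benzyl trans-2,4-dioxo-6-[(2-pentyl-1,3-dioxolan-2-yl)methyl]cyclohexane-1-carboxylate (racemic), via Michael adduct 7 (not isolated)
Conditions: NaH (1.1 equiv), THF, 0 °C; add 5, 0 °C → rt, then 65 °C; 0 °C, aq. HCl to pH 4
Reagents that add atoms: none
Why: Michael–Claisen annulation, the classical malonate–enone route to 6-substituted 2,4-dioxocyclohexane-1-carboxylates. The soft sodium enolate of 6 adds 1,4 to the unhindered enone 5 (bond C1–C6) to give 7; proton transfer then provides, in equilibrium, the methyl ketone enolate, whose carbon C3 attacks one of the two equivalent benzyl ester carbonyls (bond C2–C3) and expels benzyloxide. The closure is a 6-(enolendo)-exo-trig Claisen condensation, with the enolate double bond C3=C4 inside the new ring and the ester C=O outside it, a favoured mode for six-membered rings. It is driven forward because the released benzyloxide deprotonates the product at C3 to a stabilized dione enolate, so one equivalent of base suffices. Regiochemistry of closure is fixed because only the methyl carbon reaches an ester through a six-membered transition state (C5 would close a four-membered ring), and 1,4- over 1,2-addition follows from the stabilized nucleophile. The new stereocentres C1 and C6 are set under thermodynamic control: C1 is an epimerizable β-keto ester carbon and should settle trans to the C6 substituent with both groups equatorial; the product is racemic and both centres are erased in step 5, so no further control is needed. The malonate anion is too weak a base to deprotonate the γ-CH2 of 5 appreciably, which suppresses β-elimination of a ketal oxygen, and the cold work-up at pH 4 protonates the dione without hydrolysing the dioxolane.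

Step 5
Reactants: 8 benzyl trans-2,4-dioxo-6-[(2-pentyl-1,3-dioxolan-2-yl)methyl]cyclohexane-1-carboxylate
Product: 11 benzyl 2,4-dihydroxy-6-[(2-pentyl-1,3-dioxolan-2-yl)methyl]benzoate, via bis-silyl dienol ether 9 (not isolated), via bis-silyl aryl ether 10 (not isolated)
Conditions: Me3SiCl (2.5 equiv), Et3N (3 equiv), PhMe, 0 °C → rt; filter, concentrate; DDQ (1.05 equiv), PhMe, 0 °C → rt; then K2CO3 (cat.), MeOH, rt
Reagents that add atoms: none
Why: Silylation of both enolic oxygens locks the ring as a 2,4-dioxygenated cyclohexa-1,3-diene; DDQ dehydrogenation (hydride abstraction at C6 to a cation stabilized by both oxygens, then loss of a C5 proton) aromatizes it, as known for silyloxy and alkoxy cyclohexadienes. Methanolysis frees both phenols. The conditions are non-acidic and free of hydrogen, so dioxolane and benzyl ester should survive, and the benzylic CH2 is meta to both oxygens and not activated toward DDQ.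

Step 6
Reactants: 11 benzyl 2,4-dihydroxy-6-[(2-pentyl-1,3-dioxolan-2-yl)methyl]benzoate
Product: 12 benzyl 2-hydroxy-4-methoxy-6-[(2-pentyl-1,3-dioxolan-2-yl)methyl]benzoate
Conditions: MeI (1.1 equiv), K2CO3 (1.2 equiv), acetone, rt → 40 °C
Reagents that add atoms: iodomethane, CI
Why: Williamson etherification; O4–H is the more acidic, unchelated phenol, whereas O2–H is hydrogen-bonded to the ester carbonyl and should not react under these mild conditions.

Step 7
Reactants: 12 benzyl 2-hydroxy-4-methoxy-6-[(2-pentyl-1,3-dioxolan-2-yl)methyl]benzoate
Product: 13 2-hydroxy-4-methoxy-6-[(2-pentyl-1,3-dioxolan-2-yl)methyl]benzoic acid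
Conditions: H2 (1 atm), 10% Pd/C, EtOAc, rt; filter, concentrate below 30 °C, use at once in step 11
Reagents that add atoms: none
Why: Hydrogenolysis of the benzyl ester under neutral conditions, independent of the steric hindrance at the carbonyl; aryl methyl ether and dioxolane are inert. The acid is not stored because it sits next to an acid-labile ketal.

Step 8
Reactants: 11 benzyl 2,4-dihydroxy-6-[(2-pentyl-1,3-dioxolan-2-yl)methyl]benzoate
Product: 14 benzyl 2-hydroxy-6-[(2-pentyl-1,3-dioxolan-2-yl)methyl]-4-(prop-2-en-1-yloxy)benzoate
Conditions: allyl bromide (1.1 equiv), K2CO3 (1.2 equiv), acetone, rt → 50 °C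
Reagents that add atoms: allyl bromide, C=CCBr
Why: Williamson etherification with the same chelation-based selectivity for O4′ as in step 6; allyl is chosen because its removal is orthogonal to benzyl ester and dioxolane.

Step 9
Reactants: 14 benzyl 2-hydroxy-6-[(2-pentyl-1,3-dioxolan-2-yl)methyl]-4-(prop-2-en-1-yloxy)benzoate
Product: 15 benzyl 2-methoxy-6-[(2-pentyl-1,3-dioxolan-2-yl)methyl]-4-(prop-2-en-1-yloxy)benzoate
Conditions: MeI (5 equiv), K2CO3 (3 equiv), DMF, 50 °C
Reagents that add atoms: iodomethane, CI
Why: Williamson methylation of the chelated phenol, which needs the dipolar solvent, excess reagent and warming; the allyl ether is far below its Claisen rearrangement temperature, and benzyl ester and ketal are inert to carbonate.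

Step 10
Reactants: 15 benzyl 2-methoxy-6-[(2-pentyl-1,3-dioxolan-2-yl)methyl]-4-(prop-2-en-1-yloxy)benzoate
Product: 16 benzyl 4-hydroxy-2-methoxy-6-[(2-pentyl-1,3-dioxolan-2-yl)methyl]benzoate
Conditions: Pd(PPh3)4 (3 mol%), morpholine (3 equiv), THF, rt
Reagents that add atoms: none
Why: Tsuji–Trost deallylation; zerovalent palladium ionizes the aryl allyl ether to a π-allyl complex and phenoxide, and morpholine traps the allyl group. The hindered benzyl ester is neither ionized nor aminolysed under these conditions.

Step 11
Reactants: 13 2-hydroxy-4-methoxy-6-[(2-pentyl-1,3-dioxolan-2-yl)methyl]benzoic acid; 16 benzyl 4-hydroxy-2-methoxy-6-[(2-pentyl-1,3-dioxolan-2-yl)methyl]benzoate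
Product: 17 benzyl 4-({2-hydroxy-4-methoxy-6-[(2-pentyl-1,3-dioxolan-2-yl)methyl]benzoyl}oxy)-2-methoxy-6-[(2-pentyl-1,3-dioxolan-2-yl)methyl]benzoate
Conditions: DCC (1.2 equiv), DMAP (0.1 equiv), CH2Cl2, 0 °C → rt
Reagents that add atoms: none
Why: Steglich (carbodiimide) esterification, the standard way to join depside halves. O4′–H of 16 is the only unchelated hydroxyl present, while O2–H of 13 is hydrogen-bonded and a poor nucleophile. Both ketones are masked, so the activated carboxyl cannot be captured by an enol to give an isocoumarin.

Step 12
Reactants: 17 benzyl 4-({2-hydroxy-4-methoxy-6-[(2-pentyl-1,3-dioxolan-2-yl)methyl]benzoyl}oxy)-2-methoxy-6-[(2-pentyl-1,3-dioxolan-2-yl)methyl]benzoate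
Product: 18 benzyl 4-{[2-hydroxy-4-methoxy-6-(2-oxoheptyl)benzoyl]oxy}-2-methoxy-6-(2-oxoheptyl)benzoate
Conditions: 1 M aq. HCl/THF (1:3), rt
Reagents that add atoms: water, O
Why: Acid-catalysed hydrolysis of two dialkyl-ketone dioxolanes, which should be much faster than hydrolysis of the hindered aryl and benzyl esters in dilute acid at room temperature. It is run before the ring B acid is freed, so no free carboxyl is present to lactonize onto a ketone enol.

Step 13
Reactants: 18 benzyl 4-{[2-hydroxy-4-methoxy-6-(2-oxoheptyl)benzoyl]oxy}-2-methoxy-6-(2-oxoheptyl)benzoate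
Product: 19 4-{[2-hydroxy-4-methoxy-6-(2-oxoheptyl)benzoyl]oxy}-2-methoxy-6-(2-oxoheptyl)benzoic acid (target)
Conditions: H2 (1 atm), 10% Pd/C, EtOAc, rt
Reagents that add atoms: none
Why: Hydrogenolysis of the benzyl ester under neutral conditions; aliphatic ketones, the aryl ester and the aryl ethers are not reduced at atmospheric pressure, and the acid is released without acid or base.

## Compound list

1 | methyl 3-oxooctanoate | CCCCCC(=O)CC(=O)OC | starting material
2 | methyl 2-(2-pentyl-1,3-dioxolan-2-yl)acetate | CCCCCC1(CC(=O)OC)OCCO1 | intermediate
3 | 2-(2-pentyl-1,3-dioxolan-2-yl)acetaldehyde | CCCCCC1(CC=O)OCCO1 | intermediate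
4 | 1-(triphenylphosphoranylidene)propan-2-one | CC(=O)C=P(c1ccccc1)(c1ccccc1)c1ccccc1 | starting material
5 | (E)-5-(2-pentyl-1,3-dioxolan-2-yl)pent-3-en-2-one | CC(=O)/C=C/CC1(CCCCC)OCCO1 | intermediate
6 | dibenzyl malonate | O=C(CC(=O)OCc1ccccc1)OCc1ccccc1 | starting material
7 | dibenzyl 2-[4-oxo-1-(2-pentyl-1,3-dioxolan-2-yl)pentan-2-yl]malonate (racemic, one enantiomer drawn; formed in the flask, not isolated) | CC(=O)C[C@@H](CC1(CCCCC)OCCO1)C(C(=O)OCc1ccccc1)C(=O)OCc1ccccc1 | intermediate
8 | benzyl trans-2,4-dioxo-6-[(2-pentyl-1,3-dioxolan-2-yl)methyl]cyclohexane-1-carboxylate (racemic, one enantiomer drawn) | O=C(OCc1ccccc1)[C@@H]1C(=O)CC(=O)C[C@H]1CC2(CCCCC)OCCO2 | intermediate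
9 | benzyl 6-[(2-pentyl-1,3-dioxolan-2-yl)methyl]-2,4-bis(trimethylsilyloxy)cyclohexa-1,3-diene-1-carboxylate (racemic, one enantiomer drawn; formed in the flask, not isolated) | O=C(OCc1ccccc1)C1=C(O[Si](C)(C)C)C=C(O[Si](C)(C)C)C[C@H]1CC2(CCCCC)OCCO2 | intermediate
10 | benzyl 6-[(2-pentyl-1,3-dioxolan-2-yl)methyl]-2,4-bis(trimethylsilyloxy)benzoate (formed in the flask, not isolated) | O=C(OCc1ccccc1)c1c(O[Si](C)(C)C)cc(O[Si](C)(C)C)cc1CC1(CCCCC)OCCO1 | intermediate
11 | benzyl 2,4-dihydroxy-6-[(2-pentyl-1,3-dioxolan-2-yl)methyl]benzoate | O=C(OCc1ccccc1)c1c(O)cc(O)cc1CC1(CCCCC)OCCO1 | intermediate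
12 | benzyl 2-hydroxy-4-methoxy-6-[(2-pentyl-1,3-dioxolan-2-yl)methyl]benzoate | O=C(OCc1ccccc1)c1c(O)cc(OC)cc1CC1(CCCCC)OCCO1 | intermediate
13 | 2-hydroxy-4-methoxy-6-[(2-pentyl-1,3-dioxolan-2-yl)methyl]benzoic acid | O=C(O)c1c(O)cc(OC)cc1CC1(CCCCC)OCCO1 | intermediate
14 | benzyl 2-hydroxy-6-[(2-pentyl-1,3-dioxolan-2-yl)methyl]-4-(prop-2-en-1-yloxy)benzoate | O=C(OCc1ccccc1)c1c(O)cc(OCC=C)cc1CC1(CCCCC)OCCO1 | intermediate
15 | benzyl 2-methoxy-6-[(2-pentyl-1,3-dioxolan-2-yl)methyl]-4-(prop-2-en-1-yloxy)benzoate | O=C(OCc1ccccc1)c1c(OC)cc(OCC=C)cc1CC1(CCCCC)OCCO1 | intermediate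
16 | benzyl 4-hydroxy-2-methoxy-6-[(2-pentyl-1,3-dioxolan-2-yl)methyl]benzoate | O=C(OCc1ccccc1)c1c(OC)cc(O)cc1CC1(CCCCC)OCCO1 | intermediate
17 | benzyl 4-({2-hydroxy-4-methoxy-6-[(2-pentyl-1,3-dioxolan-2-yl)methyl]benzoyl}oxy)-2-methoxy-6-[(2-pentyl-1,3-dioxolan-2-yl)methyl]benzoate | CCCCCC1(Cc2cc(OC)cc(O)c2C(=O)Oc2cc(CC3(CCCCC)OCCO3)c(C(=O)OCc3ccccc3)c(OC)c2)OCCO1 | intermediate
18 | benzyl 4-{[2-hydroxy-4-methoxy-6-(2-oxoheptyl)benzoyl]oxy}-2-methoxy-6-(2-oxoheptyl)benzoate | CCCCCC(=O)Cc1cc(OC)cc(O)c1C(=O)Oc1cc(CC(=O)CCCCC)c(C(=O)OCc2ccccc2)c(OC)c1 | intermediate
19 | 4-{[2-hydroxy-4-methoxy-6-(2-oxoheptyl)benzoyl]oxy}-2-methoxy-6-(2-oxoheptyl)benzoic acid (CNP0177576.0) | CCCCCC(=O)Cc1cc(OC)cc(O)c1C(=O)Oc1cc(CC(=O)CCCCC)c(C(=O)O)c(OC)c1 | target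

## Step count and least certain steps

Total: 13 steps. Longest linear sequence: 11 steps (steps 1–5, 8–10, 11–13); the ring A branch (steps 6–7) joins at step 11.

Step 4 (key step). Most likely failures:
- deprotonation of the γ-CH2 of 5 followed by β-elimination that opens the dioxolane;
- stalling at the Michael stage, because the adduct rests as a stabilized malonate anion and the ring closure has to pass through the scarce methyl ketone enolate;
- loss of the ketal during an over-acidic work-up.

Fallback, from 3 back to 8 with the other classical bond set of dihydroresorcylate synthesis (C1–C6 and C3–C4): Wittig olefination of 3 with benzyl (triphenylphosphoranylidene)acetate should give benzyl (E)-4-(2-pentyl-1,3-dioxolan-2-yl)but-2-enoate F1, an acceptor with a less acidic γ-CH2 than the enone. Conjugate addition of the sodium enolate of benzyl acetoacetate (NaH, THF) should give dibenzyl 2-acetyl-3-[(2-pentyl-1,3-dioxolan-2-yl)methyl]pentanedioate F2. On warming, the acetyl methyl enolate of F2 closes onto the unhindered CH2CO2Bn ester in a Dieckmann-type condensation and rejoins the route at 8.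

Step 5. Most likely failures:
- incomplete silylation, leaving free 1,3-dione that adds to DDQ through C3 instead of being dehydrogenated;
- over-oxidation of the electron-rich product;
- ketal loss if moisture and the acidic hydroquinone by-product act together.

Fallback, from 8 back to 12 and 14, bypassing 11 and steps 6 and 8 (one step more overall); the oxygens are differentiated in the dihydro ring and only then dehydrogenated. O-Methylation of 8 with dimethyl sulfate and K2CO3 in acetone should give benzyl trans-4-methoxy-2-oxo-6-[(2-pentyl-1,3-dioxolan-2-yl)methyl]cyclohex-3-ene-1-carboxylate F3, which DDQ in PhMe dehydrogenates to 12. In parallel, O-allylation with allyl methanesulfonate and K2CO3 should give benzyl trans-2-oxo-6-[(2-pentyl-1,3-dioxolan-2-yl)methyl]-4-(prop-2-en-1-yloxy)cyclohex-3-ene-1-carboxylate F4, which DDQ dehydrogenates to 14. Selectivity for O4 rests on chelation of the cation between O2 and the ester carbonyl and on the lower hindrance at O4. Any O2-alkylated isomer would aromatize to an unchelated phenol, which is separable; for the methyl case that isomer is 16 itself.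

Step 11 (with step 7). Most likely failures:
- slow acyl transfer from the hindered O-acylisourea, with rearrangement to the N-acylurea;
- self-acylation through O2–H of 13;
- opening of the neighbouring dioxolane by the free carboxylic acid while 13 is handled.

Fallback, from 12 back to 19, with O2 protected and the acid handled as its salt until use: benzylation of 12 (benzyl bromide, K2CO3, DMF) should give benzyl 2-(benzyloxy)-4-methoxy-6-[(2-pentyl-1,3-dioxolan-2-yl)methyl]benzoate F5. Saponification (KOH, DMSO/H2O, 80 °C, then cold acidification to pH 4) should give 2-(benzyloxy)-4-methoxy-6-[(2-pentyl-1,3-dioxolan-2-yl)methyl]benzoic acid F6. Carbodiimide coupling of F6 with 16 should give benzyl 4-({2-(benzyloxy)-4-methoxy-6-[(2-pentyl-1,3-dioxolan-2-yl)methyl]benzoyl}oxy)-2-methoxy-6-[(2-pentyl-1,3-dioxolan-2-yl)methyl]benzoate F7. Ketal hydrolysis as in step 12 should give benzyl 4-{[2-(benzyloxy)-4-methoxy-6-(2-oxoheptyl)benzoyl]oxy}-2-methoxy-6-(2-oxoheptyl)benzoate F8, and hydrogenolysis as in step 13 removes both benzyl groups to reach 19.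

Step 2. Most likely failures:
- over-reduction to the alcohol if the aluminium hemiacetal collapses before the quench;
- β-elimination with opening of the dioxolane when the β,β-dialkoxy aldehyde is handled.

Fallback, from 2 back to 3: full reduction of 2 with LiAlH4 in THF at 0 °C should give 2-(2-pentyl-1,3-dioxolan-2-yl)ethan-1-ol F9, and Parikh–Doering oxidation (SO3·pyridine, DMSO, Et3N, 0 °C) returns 3, again used crude in step 3.

## Further compounds

F1 | step 4 | benzyl (E)-4-(2-pentyl-1,3-dioxolan-2-yl)but-2-enoate | O=C(OCc1ccccc1)/C=C/CC1(CCCCC)OCCO1
F2 | step 4 | dibenzyl 2-acetyl-3-[(2-pentyl-1,3-dioxolan-2-yl)methyl]pentanedioate (mixture of racemic diastereomers) | CC(=O)C(C(=O)OCc1ccccc1)C(CC1(CCCCC)OCCO1)CC(=O)OCc1ccccc1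
F3 | step 5 | benzyl trans-4-methoxy-2-oxo-6-[(2-pentyl-1,3-dioxolan-2-yl)methyl]cyclohex-3-ene-1-carboxylate (racemic, one enantiomer drawn) | O=C(OCc1ccccc1)[C@@H]1C(=O)C=C(OC)C[C@H]1CC2(CCCCC)OCCO2
F4 | step 5 | benzyl trans-2-oxo-6-[(2-pentyl-1,3-dioxolan-2-yl)methyl]-4-(prop-2-en-1-yloxy)cyclohex-3-ene-1-carboxylate (racemic, one enantiomer drawn) | O=C(OCc1ccccc1)[C@@H]1C(=O)C=C(OCC=C)C[C@H]1CC2(CCCCC)OCCO2
F5 | step 11 | benzyl 2-(benzyloxy)-4-methoxy-6-[(2-pentyl-1,3-dioxolan-2-yl)methyl]benzoate | O=C(OCc1ccccc1)c1c(OCc2ccccc2)cc(OC)cc1CC1(CCCCC)OCCO1
F6 | step 11 | 2-(benzyloxy)-4-methoxy-6-[(2-pentyl-1,3-dioxolan-2-yl)methyl]benzoic acid | O=C(O)c1c(OCc2ccccc2)cc(OC)cc1CC1(CCCCC)OCCO1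
F7 | step 11 | benzyl 4-({2-(benzyloxy)-4-methoxy-6-[(2-pentyl-1,3-dioxolan-2-yl)methyl]benzoyl}oxy)-2-methoxy-6-[(2-pentyl-1,3-dioxolan-2-yl)methyl]benzoate | CCCCCC1(Cc2cc(OC)cc(OCc3ccccc3)c2C(=O)Oc2cc(CC3(CCCCC)OCCO3)c(C(=O)OCc3ccccc3)c(OC)c2)OCCO1
F8 | step 11 | benzyl 4-{[2-(benzyloxy)-4-methoxy-6-(2-oxoheptyl)benzoyl]oxy}-2-methoxy-6-(2-oxoheptyl)benzoate | CCCCCC(=O)Cc1cc(OC)cc(OCc2ccccc2)c1C(=O)Oc1cc(CC(=O)CCCCC)c(C(=O)OCc2ccccc2)c(OC)c1
F9 | step 2 | 2-(2-pentyl-1,3-dioxolan-2-yl)ethan-1-ol | CCCCCC1(CCO)OCCO1
A1 | alternative 1 | benzyl 4-({2-hydroxy-4-methoxy-6-[(2-pentyl-1,3-dioxolan-2-yl)methyl]benzoyl}oxy)-2-methoxy-6-[(2-pentyl-1,3-dioxolan-2-yl)methyl]benzoate (identical with 17) | CCCCCC1(Cc2cc(OC)cc(O)c2C(=O)Oc2cc(CC3(CCCCC)OCCO3)c(C(=O)OCc3ccccc3)c(OC)c2)OCCO1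
A2 | alternative 1 | benzyl 2-methoxy-6-[(2-pentyl-1,3-dioxolan-2-yl)methyl]-4-{[4-(2-pentyl-1,3-dioxolan-2-yl)but-2-ynoyl]oxy}benzoate | CCCCCC1(CC#CC(=O)Oc2cc(CC3(CCCCC)OCCO3)c(C(=O)OCc3ccccc3)c(OC)c2)OCCO1
A3 | alternative 1 | 1,3-dimethoxy-1-(trimethylsilyloxy)buta-1,3-diene (geometry at C1 immaterial) | C=C(OC)C=C(OC)O[Si](C)(C)C
A4 | alternative 2 | benzyl 2-[2-(benzyloxy)-2-oxoethyl]-6-methoxy-4-(methoxymethoxy)benzoate | COCOc1cc(OC)c(C(=O)OCc2ccccc2)c(CC(=O)OCc2ccccc2)c1
A5 | alternative 2 | 3-methoxy-5-(methoxymethoxy)-2-(trimethylsilyl)phenyl trifluoromethanesulfonate | COCOc1cc(OC)c([Si](C)(C)C)c(OS(=O)(=O)C(F)(F)F)c1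
A6 | alternative 3 | benzyl 2,4-dihydroxy-6-[(2-pentyl-1,3-dioxolan-2-yl)methyl]benzoate (identical with 11) | O=C(OCc1ccccc1)c1c(O)cc(O)cc1CC1(CCCCC)OCCO1
A7 | alternative 3 | 2,2-dimethyl-6-[2,4-dioxo-5-(2-pentyl-1,3-dioxolan-2-yl)pentyl]-4H-1,3-dioxin-4-one | CCCCCC1(CC(=O)CC(=O)CC2=CC(=O)OC(C)(C)O2)OCCO1
A8 | alternative 3 | benzyl 3,5,7-trioxo-8-(2-pentyl-1,3-dioxolan-2-yl)octanoate | CCCCCC1(CC(=O)CC(=O)CC(=O)CC(=O)OCc2ccccc2)OCCO1
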